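The earlier runs and the new flask are calculated with constants of no real substance.

The violet run is your starting point. Its last reading shows 5% isomer against 49% target, so reckon the isomer as a small correction to the target.

- violet: substrate 2 M; coupling partner 1.05 equiv; run made earlier
- flask: substrate 1.3 M; coupling partner 1.05 equiv; time 10 h

- violet (time / min: target / %, isomer of the product / %): 8.00: 19, 0; 15.0: 28, 2; 25.0: 37, 3; 30.0: 37, 0; 40.0: 46, 1; 50.0: 47, 3; 60.0: 49, 5

(scatter of a reading: 1.5 percentage points)

- the earlier runs were read with a standard deviation of 1.5 percentage points
- steps under discussion: substrate + coupling partner <-> isomer of the product; substrate + coupling partner <-> target; coupling partner <-> dormant form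

- share of target in target plus isomer of the product at 2.0 min
- share of target in target plus isomer of the product at 30 min
- share of target in target plus isomer of the product at 10 h

Summing the violet readings gives isomer over target of 0.0532, the inverse of a selectivity factor. Both forward steps run on [substrate][coupling partner], so that product cancels in the ratio, and I reckon the early share in this flask at 94.9%.

Next, the first violet reading, with the two reagents taken as equal, gives a forward constant of 0.880 L mol⁻¹ h⁻¹. Where the target flattens, take forward and back as equal. With [substrate] at 0.920 M, the back constant is 0.760 h⁻¹.

That link is weak, because it counts all the partner as free, and the dormant form was never read. I guess that 0.5 of it is dormant, which no reading tests, and the back constant becomes 0.380 h⁻¹. Its half-life, 1.82 h, is shorter than 10 h, so the target can stand in balance. Isomer then forms at the ratio times the back rate, and isomer over target climbs by the leak constant 0.0202 h⁻¹, with the charge cancelled again. After 10 h in this flask I reckon the ratio at 0.255, so I commit to a share of 79.7%.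

The forecast gave 95%, 94% and, lower than my figure, 65% at the end, noting: “Whether the isomer is truly favoured is poorly determined”.

The flask gives 95.8%, 95.4% and 83.7%.

    substrate + coupling partner ⇌ isomer of the product (K = 2.01 L mol⁻¹, k = 0.0330 L mol⁻¹ h⁻¹)
    substrate + coupling partner ⇌ target (K = 2.00 L mol⁻¹, k = 0.751 L mol⁻¹ h⁻¹)
    coupling partner ⇌ dormant form (K = 0.993, k = 0.193 h⁻¹)

In this flask, target peaked at 2.48 h, and by 1.00 h its step had 100% of its turnover behind it, while the dormant step had 88% behind it by 5.00 h. The isomer step ran on, reaching half its turnover up to 10 h at 3.13 h, with 51.7% of the substrate charge and 27.7% of the partner charge still present at 10.0 h. Between 1.00 h and 10.0 h, isomer over target in this flask rose on average by 0.0156 h⁻¹, slower than my 0.0202 h⁻¹, and my share stands 4 percentage points below the flask's.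

For a neighbour flask with 1.80 equiv of partner, the leak constant contains no charge, so my reckoning again gives 79.7% at 10 h. The computed share in that flask is 83.6%, with 54.7% target.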